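(The numbers are those of an exercise; the rest is arithmetic.)

Which set-up keeps the largest share of mono adduct among everything that became mono adduct or double product?

    starting material + partner → mono adduct + by-product (k1 = 2.3 × 10⁻⁵ /M/s)
    partner + mono adduct → double product + by-product (k2 = 1.3 × 10⁻⁵ /M/s)
    starting material ⇌ dormant form (K3 = 0.98, k3 = 4.1 × 10⁻⁶ /s)

| setting | summer | spring | autumn | dawn |
|---|---|---|---|---|
| starting material | 0.50 M | 0.50 M | 0.50 M | 0.50 M |
| partner | 0.450 M | 0.450 M | 0.450 M (fed, over 10.0 d) | 0.450 M |
| remark | one stirred flow tank at steady state, fed with the mixture as stated, mean residence time 20 d | a single well-mixed tank run continuously and read at steady state, 200 d in it on average | a stirred flask in which partner is dosed at a steady rate over 10.0 d without added volume, worked up at 20 d | a closed flask charged with all of it at once and left for 20 d |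
| time |  |  | 20 d | 20 d |

* the set-up with the highest share of mono adduct in all that became mono adduct or double product, at the outlet or at the end ("none" if the first two lie within 2 percentage points) (summer / spring / autumn / dawn / none)
* share of mono adduct in all that became mono adduct or double product, at the outlet or at the end, summer
* share of mono adduct in all that became mono adduct or double product, at the outlet or at the end, spring
* share of mono adduct in all that became mono adduct or double product, at the outlet or at the end, autumn
* share of mono adduct in all that became mono adduct or double product, at the outlet or at the end, dawn

- the stated concentrations are those of everything mixed, before any reaction; amounts are the same in each set-up
- the feed brings no volume worth counting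
- run time (autumn): 20 d

- You asked for a quick number, so start with the spring tank, whose balance can be done by hand.
- Count turnovers in a steady tank: the first step makes what leaves as mono adduct plus double product, and the second step makes what leaves as double product.
- Divide the two balances, and partner and stay cancel. Call 0.565 the selectivity factor, the second step's constant over the first step's.
- Multiply it by the converted amount per starting material left: that gives double product per mono adduct, and the share is one over one plus this.
- Take the partner as used up in spring, an assumption resting on 199 turnovers per stay at the charged starting material. Each double product took two partners, which gives the converted amount from the share.
- Split what remains by 0.98 between starting material and dormant form, because the two exchange 70.8 times per stay.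
- Start from a share of 0.5. The first round gives 37.3%, and the second gives 41.9%. Commit to that for spring and stop, since the flasks have no steady balance.
- Read the forecast: summer 46.7%, spring 41.4%, autumn 53.8%, dawn 56%, best dawn, with the warning “Dawn leads autumn by only about 2 points”. My spring number stands above its number.
- Dawn comes first at 58.6%, ahead of autumn at 53.8%, summer at 46.7% and spring at 41.4%. The spring outlet holds 22.4% starting material and 32.8% double product, in percent of the starting material charged. Put the spring share back through 0.565: it means 2.51 converted per starting material left. Now strike the dormant step from the spring tank and drop the dormant split from the same two rounds: they give 54.1%, then 52.3%, and that tank reads 53.3%.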